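**Retrosynthetic overview**

1. Route map: 1 → 2 → [3] → 4; 4 + 5 → [6] → [7] → 8 → 9 (square brackets = formed in the flask, not isolated).
2. 9 ⇐ 8: the C1 carbinol comes from catalyst-controlled transfer hydrogenation of the (4S)-tetralone, cis to the C4 aryl.
3. 8 ⇐ 7 (key disconnection, C3–C4): a cyclopropanol serves as a ketone homoenolate whose β-carbon C3 attacks the quinone-methide carbon C4. Both carbons are electrophilic in normal carbonyl and benzylic chemistry. This bond closes the carbocycle and sets C4.
4. 7 ⇐ 6 ⇐ 4 + 5: the C4–C1' bond comes from Friedel–Crafts para-alkylation of the naphthol by a lactol, in the same flask. 4 ⇐ 2 ⇐ 1: C4 comes from Br/Li exchange and DMF; the cyclopropane (C2, C3) comes from a Kulinkovich reaction.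
5. Ring order: both benzenoid units are bought; cyclopropane (step 1) → transient five-membered oxacycle (steps 2 and 3) → six-membered carbocycle of the tetralin (step 3).

Assumptions and labels: 1 and 5 are taken as catalogue chemicals; the TRIP enantiomer that gives the 4S ketone in step 3 is chosen by trial (the sense of induction of this new cyclization is untested); C1–C8a follow the tetralin numbering of the target and C1' is the naphthyl carbon bonded to C4.

**Route**

Step 1
Reactants: 1 methyl 2-bromo-3-methoxybenzoate
Product: 2 1-(2-bromo-3-methoxyphenyl)cyclopropan-1-ol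
Conditions: EtMgBr (3.0 equiv, added over 2 h), Ti(OiPr)4 (0.3 equiv), THF, 0 °C to rt; then H2O
Reagents that add atoms: ethylmagnesium bromide, CC[Mg]Br
Why: Kulinkovich reaction: the titanacyclopropane made from EtMgBr and Ti(OiPr)4 adds twice to the ester carbonyl as a 1,2-dicarbanion, which leaves the aryl bromide and aryl ether untouched and creates no stereocenter.

Step 2
Reactants: 2 1-(2-bromo-3-methoxyphenyl)cyclopropan-1-ol
Product: 4 4'-methoxy-3'H-spiro[cyclopropane-1,1'-isobenzofuran]-3'-ol (racemic lactol), via dilithio aryl alkoxide 3 (not isolated)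
Conditions: n-BuLi (2.2 equiv), THF, −78 °C; DMF (3 equiv), −78 to 0 °C; then H2O
Reagents that add atoms: N,N-dimethylformamide, CN(C)C=O
Why: O–H deprotonation and bromine–lithium exchange give aryllithium 3, which is formylated by DMF (Bouveault aldehyde synthesis); the hydroxy aldehyde closes to the five-membered lactol, whose new carbon is a labile racemic center that is erased in step 3.

Step 3
Reactants: 4 4'-methoxy-3'H-spiro[cyclopropane-1,1'-isobenzofuran]-3'-ol; 5 8-methoxynaphthalen-1-ol
Product: 8 (4S)-4-(4-hydroxy-5-methoxynaphthalen-1-yl)-5-methoxy-3,4-dihydronaphthalen-1(2H)-one, via spiro phthalan Friedel–Crafts adduct 6 (not isolated), via para-quinone methide cyclopropanol 7 (not isolated)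
Conditions: TRIP [3,3'-bis(2,4,6-triisopropylphenyl)-1,1'-binaphthyl-2,2'-diyl hydrogen phosphate] (10 mol %, the enantiomer that gives the 4S ketone), 4 Å MS, PhMe (0.02 M), 0 °C, 12 h; then 50 °C, 24 h
Reagents that add atoms: none
Why: Proposed new method: the chiral phosphoric acid ionizes lactol 4 to a cyclic benzylic oxocarbenium ion that alkylates 5 at C4 (para to OH, the more reactive α-position; the peri O–H···OMe hydrogen bond keeps the acid from steering the electrophile ortho) to give cyclopropyl ether 6 (Friedel–Crafts); on warming, the same acid reversibly opens the doubly benzylic C–O bond of 6 to para-quinone methide 7, in which the acid protonates the quinone-methide oxygen while its phosphoryl oxygen binds the freed cyclopropanol O–H, so that the strained, oxygen-activated C1–C3 σ-bond attacks C4 through C3 (cyclopropanol as ketone homoenolate; irreversible, driven by ring strain, C=O formation and rearomatization) inside the chiral ion pair, which selects the C4 face (4S) and closes the six-membered ring, with O-reclosure to 6 only a reversible resting state; closest known reactions are phosphoric acid catalyzed enantioselective 1,6-additions to para-quinone methides made in situ from para-hydroxybenzyl alcohols, and ring-opening homo-Mannich and Lewis acid mediated homoenolate alkylations of cyclopropanols.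

Step 4
Reactants: 8 (4S)-4-(4-hydroxy-5-methoxynaphthalen-1-yl)-5-methoxy-3,4-dihydronaphthalen-1(2H)-one
Product: 9 (1S,4S)-4-(4-hydroxy-5-methoxynaphthalen-1-yl)-5-methoxy-1,2,3,4-tetrahydronaphthalen-1-ol
Conditions: RuCl[(S,S)-TsDPEN](p-cymene) (1 mol %), HCO2H/Et3N (5:2), EtOAc, 40 °C
Reagents that add atoms: none
Why: Noyori–Ikariya asymmetric transfer hydrogenation: the (S,S) catalyst gives (S)-carbinols from 1-tetralones, which sets C1 as S, and this hydride delivery is anti to the pseudoaxial C4 naphthyl (the substrate's own preference), so catalyst and substrate are matched for the 1,4-cis alcohol while the phenol, the aryl ethers and C4 are untouched.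

**Compound list**

1 | methyl 2-bromo-3-methoxybenzoate | COC(=O)c1cccc(OC)c1Br | starting material
2 | 1-(2-bromo-3-methoxyphenyl)cyclopropan-1-ol | COc1cccc(C2(O)CC2)c1Br | intermediate
3 | lithium 1-(2-lithio-3-methoxyphenyl)cyclopropan-1-olate (formed in the flask) | COc1cccc(C2(O[Li])CC2)c1[Li] | intermediate
4 | 4'-methoxy-3'H-spiro[cyclopropane-1,1'-isobenzofuran]-3'-ol, racemic lactol of 2-(1-hydroxycyclopropyl)-6-methoxybenzaldehyde | COc1cccc2c1C(O)OC21CC1 | intermediate
5 | 8-methoxynaphthalen-1-ol | COc1cccc2cccc(O)c12 | starting material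
6 | 3'-(4-hydroxy-5-methoxynaphthalen-1-yl)-4'-methoxy-3'H-spiro[cyclopropane-1,1'-isobenzofuran], racemic (formed in the flask) | COc1cccc2c1C(c1ccc(O)c3c(OC)cccc13)OC21CC1 | intermediate
7 | 4-{[2-(1-hydroxycyclopropyl)-6-methoxyphenyl]methylidene}-8-methoxynaphthalen-1(4H)-one (formed in the flask) | COc1cccc(C2(O)CC2)c1C=C1C=CC(=O)c2c(OC)cccc21 | intermediate
8 | (4S)-4-(4-hydroxy-5-methoxynaphthalen-1-yl)-5-methoxy-3,4-dihydronaphthalen-1(2H)-one | COc1cccc2c1[C@H](c1ccc(O)c3c(OC)cccc13)CCC2=O | intermediate
9 | (1S,4S)-4-(4-hydroxy-5-methoxynaphthalen-1-yl)-5-methoxy-1,2,3,4-tetrahydronaphthalen-1-ol | COc1cccc2c1[C@H](c1ccc(O)c3c(OC)cccc13)CC[C@@H]2O | target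

**Totals**

Total step count: 4. Longest linear sequence: 4 steps (1 → 2 → 4 → 8 → 9); naphthol 5 is used as bought and enters at step 3.

**Steps most likely to fail, with fallbacks**

Step 3 is the least certain. The cyclopropanol C–C attack is untested and may not take over from reversible O-closure, so the reaction could stall at 6. The acid may also give low ee, and some ortho-alkylation of 5 is possible. The fallback splits the cascade and gives up catalyst control of C4. It sets out from 4 and 5: diphenyl phosphate (5 mol %) in CH2Cl2 at 0 °C stops at spiro phthalan 6, which is isolated. TiCl4 (2.2 equiv, CH2Cl2, −78 to −20 °C) then opens the doubly benzylic C–O bond and turns the cyclopropoxide into a titanium homoenolate that closes onto the benzylic cation, giving the racemic ketone F1. The step 4 catalyst reduces both enantiomers of F1 to the 1S carbinol. The 4S half becomes 9, and the 4R half becomes the (1S,4R)-trans alcohol F2, a diastereomer removed by chromatography (at most 50 % yield of 9 from F1). The route is rejoined at 9.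

Step 1 is next. With a hindered ortho-bromo aryl ester the Kulinkovich reaction can stop at ketone or tertiary alcohol by-products or lose bromine. The fallback builds the cyclopropanol by cyclopropanating a silyl enol ether. It sets out from 1: Me3SiCH2Li (2.2 equiv, THF, 0 °C; then MeOH) gives the methyl ketone 1-(2-bromo-3-methoxyphenyl)ethan-1-one F3. TMSOTf/Et3N (CH2Cl2, 0 °C) gives the silyl enol ether F4. Et2Zn/CH2I2 (CH2Cl2, 0 °C, Furukawa–Simmons–Smith) gives the siloxycyclopropane F5. K2CO3 in MeOH removes silicon, and the route is rejoined at 2.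

Step 4 is third. The catalyst and the remote C4 substituent could prove mismatched, or the free naphthol could slow the ruthenium hydride, giving poor conversion or a low cis:trans ratio. The fallback hands stereocontrol to the substrate. It sets out from 8: LiBH(s-Bu)3 (2.5 equiv, THF, −78 °C) attacks the carbonyl anti to the C4 naphthyl, which the peri methoxy group forces pseudoaxial, and gives the cis alcohol. The minor C1 epimer, the (1R,4S)-trans alcohol F6, is removed by chromatography, and the route is rejoined at 9.

**Further compounds**

F1 | step 3 | racemic 4-(4-hydroxy-5-methoxynaphthalen-1-yl)-5-methoxy-3,4-dihydronaphthalen-1(2H)-one | COc1cccc2c1C(c1ccc(O)c3c(OC)cccc13)CCC2=O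
F2 | step 3 | (1S,4R)-4-(4-hydroxy-5-methoxynaphthalen-1-yl)-5-methoxy-1,2,3,4-tetrahydronaphthalen-1-ol | COc1cccc2c1[C@@H](c1ccc(O)c3c(OC)cccc13)CC[C@@H]2O
F3 | step 1 | 1-(2-bromo-3-methoxyphenyl)ethan-1-one | COc1cccc(C(C)=O)c1Br
F4 | step 1 | {[1-(2-bromo-3-methoxyphenyl)ethenyl]oxy}trimethylsilane | COc1cccc(C(=C)O[Si](C)(C)C)c1Br
F5 | step 1 | [1-(2-bromo-3-methoxyphenyl)cyclopropoxy]trimethylsilane | COc1cccc(C2(O[Si](C)(C)C)CC2)c1Br
F6 | step 4 | (1R,4S)-4-(4-hydroxy-5-methoxynaphthalen-1-yl)-5-methoxy-1,2,3,4-tetrahydronaphthalen-1-ol | COc1cccc2c1[C@H](c1ccc(O)c3c(OC)cccc13)CC[C@H]2O
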